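**Plan**
1. Retrosynthetic cuts, in order:
   - C4–C4a, read backwards as a 1,2-acyl shift that returns C4 to C8a and leaves a spiro-dienone.
   - O1–C8a, an oxidative dearomatising etherification.
   - The aryl–C4 bond, a Heck reaction.
   - The C–O bonds at C4 and in the side chain, a double Markovnikov hydration.
2. Enabling feature: in the benzene ring, C6–OH stands para to C8a–O1, and the acyl carbon C4 sits on C4a, ortho to C8a. The arene is therefore the aromatised form of a cyclohexa-2,5-dienone (C6 as the carbonyl) whose C8a is a spiro centre bearing both O1 and C4.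
3. Forward order: 2-bromo-4-iodophenol is joined to (R)-linalool and both alkenes are hydrated. The tertiary alcohol then closes a five-membered oxa-spiro ring on the para carbon of the phenol. The ring carbinol is raised to the ketone, and acid expands the five-membered ring to the pyranone ring while the arene and C6–OH are regenerated.
4. Helper: the benzylic carbon stays at carbinol level, as its triethylsilyl ether, during the dearomatisation, because an acyl group there would shut the oxidation down. It is oxidised only afterwards.
5. Stereochemistry: C2 is the carbinol carbon of (R)-linalool and none of its four bonds is ever broken. The transient centres (C4 carbinol, spiro carbon) are uncontrolled and are erased.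

Key step: step 9

Assumption: commercial (R)-(−)-linalool is taken as enantiomerically pure; because C2 is never touched, its enantiomeric composition passes unchanged into the target.
Numbering: chromanone numbering (O1, C2, C3, C4, C4a, C5–C8, C8a) is used for the target. Spiro numbering (O1, C2, C3, C4, spiro C5, C6–C10, Br on C7, carbonyl C8) is used for 8–11.

**Step 1**
Reactants: 1 2-bromo-4-iodophenol
Product: 2 tert-butyl(2-bromo-4-iodophenoxy)dimethylsilane
Conditions: TBSCl (1.1 equiv), imidazole (2 equiv), CH2Cl2, rt
Reagents that add atoms: tert-butyldimethylsilyl chloride, CC(C)(C)[Si](C)(C)Cl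
Why: Routine silylation of a phenol; the silyl ether keeps the acidic, oxidisable OH out of the palladium and cobalt steps and can later be removed without touching an alkyl silyl ether.

**Step 2**
Reactants: 2 tert-butyl(2-bromo-4-iodophenoxy)dimethylsilane; 3 (R)-(−)-linalool
Product: 4 (1E,3R)-1-[3-bromo-4-(tert-butyldimethylsilyloxy)phenyl]-3,7-dimethylocta-1,6-dien-3-ol
Conditions: Pd(OAc)2 (5 mol %), nBu4NCl (1 equiv), NaHCO3 (2.5 equiv), DMF, 50 °C
Reagents that add atoms: none
Why: Mizoroki–Heck reaction of a tertiary allylic alcohol: zerovalent palladium inserts into C–I well before C–Br at this temperature, the aryl group goes to the unhindered vinyl terminus, and because the carbinol carbon bears no hydrogen the β-hydride elimination can only give the (E)-styrene, so the stereocentre of 3 is carried over unchanged.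

**Step 3**
Reactants: 4 (1E,3R)-1-[3-bromo-4-(tert-butyldimethylsilyloxy)phenyl]-3,7-dimethylocta-1,6-dien-3-ol
Product: 5 (3R)-1-[3-bromo-4-(tert-butyldimethylsilyloxy)phenyl]-3,7-dimethyloctane-1,3,7-triol (both C1 epimers)
Conditions: Co(acac)2 (20 mol %), PhSiH3 (5 equiv), O2 (1 atm), THF, rt
Reagents that add atoms: dioxygen, O=O
Why: Mukaiyama hydration (hydrogen-atom transfer from a cobalt hydride, capture by O2, reduction in situ by the silane) run on both alkenes at once: hydrogen goes to the carbon that leaves the tertiary radical in the side chain and the benzylic radical next to the arene, which fixes both regiochemistries, while the new benzylic centre forms without control and is erased in step 8.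

**Step 4**
Reactants: 5 (3R)-1-[3-bromo-4-(tert-butyldimethylsilyloxy)phenyl]-3,7-dimethyloctane-1,3,7-triol
Product: 6 (3R)-1-[3-bromo-4-(tert-butyldimethylsilyloxy)phenyl]-3,7-dimethyl-1-(triethylsilyloxy)octane-3,7-diol (both C1 epimers)
Conditions: TESCl (1.1 equiv), imidazole (2.5 equiv), CH2Cl2, 0 °C
Reagents that add atoms: triethylsilyl chloride, CC[Si](Cl)(CC)CC
Why: Rate-controlled silylation: the secondary benzylic alcohol reacts with TESCl/imidazole at 0 °C whereas the two tertiary alcohols do not, which masks the one hydroxyl that could provoke C–C fragmentation during the phenol oxidation.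

**Step 5**
Reactants: 6 (3R)-1-[3-bromo-4-(tert-butyldimethylsilyloxy)phenyl]-3,7-dimethyl-1-(triethylsilyloxy)octane-3,7-diol
Product: 7 (3R)-1-(3-bromo-4-hydroxyphenyl)-3,7-dimethyl-1-(triethylsilyloxy)octane-3,7-diol (both C1 epimers)
Conditions: LiOAc (20 mol %), DMF/H2O (50:1), rt
Reagents that add atoms: none
Why: Carboxylate-catalysed hydrolysis of aryl silyl ethers exploits the good leaving-group ability of the ortho-bromophenoxide and leaves the alkyl triethylsilyl ether and both tertiary alcohols alone.

**Step 6**
Reactants: 7 (3R)-1-(3-bromo-4-hydroxyphenyl)-3,7-dimethyl-1-(triethylsilyloxy)octane-3,7-diol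
Product: 8 (2R)-7-bromo-2-(4-hydroxy-4-methylpentyl)-2-methyl-4-(triethylsilyloxy)-1-oxaspiro[4.5]deca-6,9-dien-8-one (epimers at C4 and C5)
Conditions: PhI(OAc)2 (1.1 equiv), (CF3)2CHOH/CH2Cl2 (1:1), −10 to 0 °C
Reagents that add atoms: none
Why: Oxidative phenol dearomatisation by a trivalent-iodine reagent in a fluoroalcohol (spiroetherification): the para carbon becomes electrophilic and is captured 5-exo-trig by the tertiary hydroxyl, helped by the gem-disubstitution at C2, so the hindered tertiary alkyl–O–ring bond forms without touching the C2–O bond (retention), and the new spiro centre, like C4, needs no control because both are erased later.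

**Step 7**
Reactants: 8 (2R)-7-bromo-2-(4-hydroxy-4-methylpentyl)-2-methyl-4-(triethylsilyloxy)-1-oxaspiro[4.5]deca-6,9-dien-8-one
Product: 9 (2R)-7-bromo-4-hydroxy-2-(4-hydroxy-4-methylpentyl)-2-methyl-1-oxaspiro[4.5]deca-6,9-dien-8-one (epimers at C4 and C5)
Conditions: HF·pyridine, pyridine, THF, 0 °C
Reagents that add atoms: none
Why: Fluoride-mediated desilylation in a weakly acidic medium frees the hindered carbinol without ever forming its alkoxide, which could break the C4–C5 bond under the pull of aromatisation.

**Step 8**
Reactants: 9 (2R)-7-bromo-4-hydroxy-2-(4-hydroxy-4-methylpentyl)-2-methyl-1-oxaspiro[4.5]deca-6,9-dien-8-one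
Product: 10 (2R)-7-bromo-2-(4-hydroxy-4-methylpentyl)-2-methyl-1-oxaspiro[4.5]deca-6,9-diene-4,8-dione (both C5 epimers)
Conditions: Dess–Martin periodinane (1.3 equiv), 2,6-lutidine (3 equiv), CH2Cl2, 0 °C to rt; water-free work-up (pentane, filtration through a short silica pad)
Reagents that add atoms: none
Why: Dess–Martin oxidation (pentavalent iodine) converts hindered secondary alcohols to ketones under buffered, non-nucleophilic conditions, the tertiary alcohol and the bromodienone are inert, the C4 centre disappears, and the water-free work-up spares the acyl group, which nucleophiles could otherwise cleave from the ring.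

**Step 9**
Reactants: 10 (2R)-7-bromo-2-(4-hydroxy-4-methylpentyl)-2-methyl-1-oxaspiro[4.5]deca-6,9-diene-4,8-dione
Product: 12 (2R)-7-bromo-6-hydroxy-2-(4-hydroxy-4-methylpentyl)-2-methylchroman-4-one, via oxocarbenium sigma-complex 11 (not isolated)
Conditions: TFA (5 equiv), CH2Cl2, 0 °C; pH 7 phosphate buffer quench
Reagents that add atoms: none
Why: Proposed new method: protonation of the C8 dienone oxygen gives a hydroxypentadienyl cation, the acyl carbon C4 shifts with its bonding pair from spiro C5 to the neighbouring ring carbon C10 while the lone pair of O1 takes up the charge at C5 (sigma-complex 11), and loss of the C10 proton gives the phenol, so that C5, C10 and C8 become C8a, C4a and C6 of 12. The closest known reaction types are the ring-enlarging dienone–phenol rearrangement of spiro[4.5]deca-6,9-dien-8-ones to tetrahydronaphthols, the 1,2-acyl shift of 4-acylcyclohexa-2,5-dienones in trifluoroacetic acid and the quinol-to-hydroquinone rearrangement; their union on a 4-alkoxy-4-acyl spirodienone is what is new. No ring is closed by a cyclisation: the five-membered ring (O1, C2, C3, C4, C5) becomes the six-membered pyranone ring because C10 is inserted between C4 and C5 by a suprafacial 1,2-shift, as the carbocycle aromatises. No stereocentre is created; C2 is a spectator whose four bonds stay intact, and both spiro epimers of 10 converge on one product because C5 becomes planar. Two selectivities are needed: carbon and not oxygen must migrate, which is secured because only the acyl shift leaves a cation stabilised by O1 (a shift of O1 would leave the charge next to the carbonyl group), and C4 must go to C10 and not to C6, which is favoured because C6 adjoins C7–Br, whose inductive pull lowers the cationic character there, and because that path leads to the crowded sigma-complex ortho to bromine instead of the one para to it. Short exposure to dilute acid at 0 °C is chosen so that the side-chain tertiary alcohol does not ionise and the β-aryloxy ketone of 12 does not open and reclose.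

**Compound list**
1 | 2-bromo-4-iodophenol | Oc1ccc(I)cc1Br | starting material
2 | tert-butyl(2-bromo-4-iodophenoxy)dimethylsilane | CC(C)(C)[Si](C)(C)Oc1ccc(I)cc1Br | intermediate
3 | (R)-(−)-linalool | CC(C)=CCC[C@@](C)(O)C=C | starting material
4 | (1E,3R)-1-[3-bromo-4-(tert-butyldimethylsilyloxy)phenyl]-3,7-dimethylocta-1,6-dien-3-ol | CC(C)=CCC[C@@](C)(O)/C=C/c1ccc(O[Si](C)(C)C(C)(C)C)c(Br)c1 | intermediate
5 | (3R)-1-[3-bromo-4-(tert-butyldimethylsilyloxy)phenyl]-3,7-dimethyloctane-1,3,7-triol, C1 epimers | CC(C)(O)CCC[C@@](C)(O)CC(O)c1ccc(O[Si](C)(C)C(C)(C)C)c(Br)c1 | intermediate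
6 | (3R)-1-[3-bromo-4-(tert-butyldimethylsilyloxy)phenyl]-3,7-dimethyl-1-(triethylsilyloxy)octane-3,7-diol, C1 epimers | CC(C)(O)CCC[C@@](C)(O)CC(O[Si](CC)(CC)CC)c1ccc(O[Si](C)(C)C(C)(C)C)c(Br)c1 | intermediate
7 | (3R)-1-(3-bromo-4-hydroxyphenyl)-3,7-dimethyl-1-(triethylsilyloxy)octane-3,7-diol, C1 epimers | CC(C)(O)CCC[C@@](C)(O)CC(O[Si](CC)(CC)CC)c1ccc(O)c(Br)c1 | intermediate
8 | (2R)-7-bromo-2-(4-hydroxy-4-methylpentyl)-2-methyl-4-(triethylsilyloxy)-1-oxaspiro[4.5]deca-6,9-dien-8-one, C4/C5 epimers | CC(C)(O)CCC[C@]1(C)CC(O[Si](CC)(CC)CC)C2(O1)C=CC(=O)C(Br)=C2 | intermediate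
9 | (2R)-7-bromo-4-hydroxy-2-(4-hydroxy-4-methylpentyl)-2-methyl-1-oxaspiro[4.5]deca-6,9-dien-8-one, C4/C5 epimers | CC(C)(O)CCC[C@]1(C)CC(O)C2(O1)C=CC(=O)C(Br)=C2 | intermediate
10 | (2R)-7-bromo-2-(4-hydroxy-4-methylpentyl)-2-methyl-1-oxaspiro[4.5]deca-6,9-diene-4,8-dione, C5 epimers | CC(C)(O)CCC[C@]1(C)CC(=O)C2(O1)C=CC(=O)C(Br)=C2 | intermediate
11 | oxocarbenium sigma-complex (C4 on sp3 C4a, charge on C8a=O1), not isolated | CC(C)(O)CCC[C@]1(C)CC(=O)C2C=C(O)C(Br)=CC2=[O+]1 | intermediate
12 | (2R)-7-bromo-6-hydroxy-2-(4-hydroxy-4-methylpentyl)-2-methylchroman-4-one | CC(C)(O)CCC[C@]1(C)CC(=O)c2cc(O)c(Br)cc2O1 | target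

**Total step count:** 9
**Longest linear sequence:** 9 steps (1 to 12)

**Steps most likely to fail**

1. **Step 9 (Proposed new method).** Four things may go wrong:
   - Competing migration toward C6.
   - Solvolytic loss of the acyl group with aromatisation.
   - β-Elimination of O1 and re-addition, which would erode the configuration at C2.
   - Ionisation of the side-chain tertiary alcohol.

   Fallback (sets out from 10, returns at 12): the acyl group is cut off on purpose instead of shifted, and the ring is then closed directly. LiOH in THF/H2O at 0 °C adds hydroxide to the activated C4 ketone. The C4–C5 bond breaks with aromatisation (retro-Claisen cleavage) to give (3R)-3-(3-bromo-4-hydroxyphenoxy)-7-hydroxy-3,7-dimethyloctanoic acid F1, in which the tertiary aryl ether is already in place. TFAA in CH2Cl2 at 0 °C gives the fully trifluoroacetylated mixed anhydride F2. On warming to rt this undergoes intramolecular Friedel–Crafts acylation ortho to the ether oxygen and para to bromine, giving the chromanone bis(trifluoroacetate) F3. NaHCO3 in MeOH at 0 °C then frees both hydroxyls to give 12.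

2. **Step 3.** Hydrogen-atom transfer to the styrene carbon next to the quaternary carbinol may be sluggish. The benzylic position may be over-oxidised to the ketone level, and the side-chain radical may be captured by the styrene.

   Fallback (sets out from 3, returns at 5): polar chemistry replaces radical chemistry, one alkene at a time. mCPBA with NaHCO3 in CH2Cl2 at 0 °C epoxidises only the electron-rich trisubstituted alkene of 3, giving (3R)-6,7-epoxy-3,7-dimethyloct-1-en-3-ol F4. LiAlH4 in THF at 0 °C opens the epoxide at its less substituted carbon to (3R)-3,7-dimethyloct-1-ene-3,7-diol F5. Heck coupling with 2 under the conditions of step 2 gives (1E,3R)-1-[3-bromo-4-(tert-butyldimethylsilyloxy)phenyl]-3,7-dimethyloct-1-ene-3,7-diol F6. Hydroboration–oxidation (BH3·THF, then NaBO3·4H2O) places boron on the benzylic carbon, away from the quaternary carbinol carbon, and gives 5.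

3. **Step 6.** The electron-poor bromophenol may be activated slowly. Capture by solvent or acetate, or ionisation of the benzylic silyl ether, could then outrun closure by the hindered tertiary hydroxyl.

   Fallback (sets out from 3, returns at 8): bromine is left out until the ring has been dearomatised.
   - Commercial 4-iodophenol is silylated as in step 1 to tert-butyl(4-iodophenoxy)dimethylsilane F7.
   - F7 is carried with 3 through the operations of steps 2 to 5, giving in turn the bromine-free Heck product F8, the bromine-free triol F9, the bromine-free triethylsilyl ether F10 and the bromine-free phenol F11.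
   - The more electron-rich phenol is oxidised with PhI(OAc)2 as in step 6 to the bromine-free spirodienone F12.
   - Br2 in CH2Cl2 at 0 °C adds to one enone double bond to give the dibromide F13. Et3N then removes HBr (bromination–dehydrobromination of an enone) to give the α-bromodienone 8.

**Further compounds**
F1 | step 9 | (3R)-3-(3-bromo-4-hydroxyphenoxy)-7-hydroxy-3,7-dimethyloctanoic acid | CC(C)(O)CCC[C@](C)(CC(=O)O)Oc1ccc(O)c(Br)c1
F2 | step 9 | mixed trifluoroacetic anhydride of F1 with phenol and tertiary alcohol as trifluoroacetates | CC(C)(OC(=O)C(F)(F)F)CCC[C@](C)(CC(=O)OC(=O)C(F)(F)F)Oc1ccc(OC(=O)C(F)(F)F)c(Br)c1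
F3 | step 9 | (2R)-7-bromo-2-methyl-2-[4-methyl-4-(trifluoroacetoxy)pentyl]-4-oxochroman-6-yl trifluoroacetate | CC(C)(OC(=O)C(F)(F)F)CCC[C@]1(C)CC(=O)c2cc(OC(=O)C(F)(F)F)c(Br)cc2O1
F4 | step 3 | (3R)-6,7-epoxy-3,7-dimethyloct-1-en-3-ol, C6 epimers | CC1(C)OC1CC[C@@](C)(O)C=C
F5 | step 3 | (3R)-3,7-dimethyloct-1-ene-3,7-diol | CC(C)(O)CCC[C@@](C)(O)C=C
F6 | step 3 | (1E,3R)-1-[3-bromo-4-(tert-butyldimethylsilyloxy)phenyl]-3,7-dimethyloct-1-ene-3,7-diol | CC(C)(O)CCC[C@@](C)(O)/C=C/c1ccc(O[Si](C)(C)C(C)(C)C)c(Br)c1
F7 | step 6 | tert-butyl(4-iodophenoxy)dimethylsilane | CC(C)(C)[Si](C)(C)Oc1ccc(I)cc1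
F8 | step 6 | (1E,3R)-1-[4-(tert-butyldimethylsilyloxy)phenyl]-3,7-dimethylocta-1,6-dien-3-ol | CC(C)=CCC[C@@](C)(O)/C=C/c1ccc(O[Si](C)(C)C(C)(C)C)cc1
F9 | step 6 | (3R)-1-[4-(tert-butyldimethylsilyloxy)phenyl]-3,7-dimethyloctane-1,3,7-triol, C1 epimers | CC(C)(O)CCC[C@@](C)(O)CC(O)c1ccc(O[Si](C)(C)C(C)(C)C)cc1
F10 | step 6 | (3R)-1-[4-(tert-butyldimethylsilyloxy)phenyl]-3,7-dimethyl-1-(triethylsilyloxy)octane-3,7-diol, C1 epimers | CC(C)(O)CCC[C@@](C)(O)CC(O[Si](CC)(CC)CC)c1ccc(O[Si](C)(C)C(C)(C)C)cc1
F11 | step 6 | (3R)-1-(4-hydroxyphenyl)-3,7-dimethyl-1-(triethylsilyloxy)octane-3,7-diol, C1 epimers | CC(C)(O)CCC[C@@](C)(O)CC(O[Si](CC)(CC)CC)c1ccc(O)cc1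
F12 | step 6 | (2R)-2-(4-hydroxy-4-methylpentyl)-2-methyl-4-(triethylsilyloxy)-1-oxaspiro[4.5]deca-6,9-dien-8-one, C4 epimers | CC(C)(O)CCC[C@]1(C)CC(O[Si](CC)(CC)CC)C2(O1)C=CC(=O)C=C2
F13 | step 6 | (2R)-6,7-dibromo-2-(4-hydroxy-4-methylpentyl)-2-methyl-4-(triethylsilyloxy)-1-oxaspiro[4.5]dec-9-en-8-one, diastereomers | CC(C)(O)CCC[C@]1(C)CC(O[Si](CC)(CC)CC)C2(O1)C=CC(=O)C(Br)C2Br
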